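The route rests on taking apart furanone ring B of the spiro benzofuran-3(2H)-one at two bonds, C-3–C-3a and O-1–C-7a, so that the phloroglucinol ring A arrives as an aryne. Ring A carries the ether oxygen (on C-7a) and the ketone (on C-3a) side by side, with the C-4 oxygen flanking C-3a. A tertiary alkoxide therefore adds to 3,5-bis(benzyloxy)benzyne meta to the flanking benzyloxy group, and the aryl anion formed at C-3a attacks the ester on the same carbinol carbon, closing ring B by the C-3–C-3a bond. The precursor is a flavan-fused methyl 3-hydroxy-2-aryl-2,3-dihydrobenzofuran-3-carboxylate, made by Norrish–Yang photocyclization of an aryl glyoxylate.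

Key step: step 7

Remark: (−)-epiafzelechin (2R,3R) is taken as a purchasable chiral-pool material that supplies both flavan stereocentres. BOB = 4-(benzyloxy)benzyl. "Furan C-2/C-3" are the CH(aryl) carbon and the quaternary carbon of the new dihydrofuran ring (furan C-3 becomes the spiro carbon).

Step 1
Reactants: 1 (−)-epiafzelechin; 2 4-(benzyloxy)benzyl chloride (four equivalents are consumed, one per hydroxyl group)
Product: 3 tetra-O-BOB-epiafzelechin (BOB ethers on O-3, O-5, O-7 and O-4')
Conditions: NaH (4.8 equiv), 2 (4.4 equiv in all), n-Bu4NI (cat.), DMF, 0 °C → rt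
Reagents that add atoms: 4-(benzyloxy)benzyl chloride (three further equivalents of 2), ClCc1ccc(OCc2ccccc2)cc1.ClCc1ccc(OCc2ccccc2)cc1.ClCc1ccc(OCc2ccccc2)cc1
Why: Fourfold Williamson etherification in which the three phenoxides and the C-3 alkoxide each take up one molecule of 2, which caps every O–H and places on O-7 the benzylic CH2 that later becomes furan C-2; no stereocentre is touched, and the low temperature guards against base-induced epimerization at flavan C-2.

Step 2
Reactants: 3 tetra-O-BOB-epiafzelechin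
Product: 4 8-bromo-tetra-O-BOB-epiafzelechin
Conditions: NBS (1 equiv), CH2Cl2, −78 → 0 °C, dark
Reagents that add atoms: N-bromosuccinimide, O=C1CCC(=O)N1Br
Why: Electrophilic aromatic bromination of the phloroglucinol-type flavan ring, which for 5,7-di-O-benzyl-type flavan-3-ols is expected at C-8 in preference to C-6; one equivalent at low temperature avoids dibromination and spares the less electron-rich BOB rings.

Step 3
Reactants: 4 8-bromo-tetra-O-BOB-epiafzelechin
Product: 6 methyl 2-oxo-2-(tetra-O-BOB-epiafzelechin-8-yl)acetate (aryl glyoxylate), via aryllithium 5 (not isolated)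
Conditions: n-BuLi, THF, −78 °C; then cannulated into (CO2Me)2 (excess), THF, −78 °C
Reagents that add atoms: dimethyl oxalate, COC(=O)C(=O)OC
Why: Bromine–lithium exchange followed by acylation of the aryllithium with an oxalate diester should give the aryl glyoxylate, because the tetrahedral adduct persists at −78 °C and the hindered ketone is not attacked a second time.

Step 4
Reactants: 6 aryl glyoxylate
Product: 7 flavan-fused methyl (2R,3R)-3-hydroxy-2-[4-(benzyloxy)phenyl]-2,3-dihydrobenzofuran-3-carboxylate (3-OH cis to the 2-aryl group)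
Conditions: hν (365 nm), degassed benzene (0.01 M), 15 °C
Reagents that add atoms: none
Why: Norrish–Yang photocyclization, the known behaviour of o-(benzyloxy)phenylglyoxylates: the excited, twisted α-keto ester abstracts a δ-hydrogen from the O-7 benzylic CH2 and the 1,5-biradical closes to the 3-hydroxy-2,3-dihydrobenzofuran, whereas the biradical from the other δ-hydrogen (flavan C-2–H, reached through O-1) cannot close without a bridgehead aromatic carbon and should return its hydrogen; in the closure the ester avoids the aryl group, which sets OH cis to aryl at the two new centres, while the distant flavan centres give no useful facial bias, so the (2R,3R) isomer 7 is to be separated by chromatography from its (2S,3S) diastereomer.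

Step 5
Reactants: 8 3,5-bis(benzyloxy)phenol
Product: 9 2-bromo-3,5-bis(benzyloxy)phenol
Conditions: NBS, i-Pr2NH (cat.), CH2Cl2, 0 °C
Reagents that add atoms: N-bromosuccinimide, O=C1CCC(=O)N1Br
Why: Amine-mediated ortho-selective bromination of a phenol; the position between OH and OBn is less hindered than the one between the two benzyloxy groups.

Step 6
Reactants: 9 2-bromo-3,5-bis(benzyloxy)phenol
Product: 12 3,5-bis(benzyloxy)-2-(trimethylsilyl)phenyl trifluoromethanesulfonate, via aryl silyl ether 10 (not isolated), via lithium 2-silylphenolate 11 (not isolated)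
Conditions: HMDS, THF, 65 °C; evaporation; n-BuLi, THF, −78 °C; Tf2O, −78 → 0 °C
Reagents that add atoms: hexamethyldisilazane, C[Si](C)(C)N[Si](C)(C)C; trifluoromethanesulfonic anhydride, O=S(=O)(OS(=O)(=O)C(F)(F)F)C(F)(F)F
Why: Standard one-pot route to an o-silylaryl triflate aryne precursor: O-silylation, bromine–lithium exchange with retro-Brook 1,3-shift of silicon from O to C, then triflation of the phenolate.

Step 7
Reactants: 7 flavan-fused hydroxy ester; 12 o-silylaryl triflate
Product: 15 perbenzylated spiro ketone (4,6-bis(benzyloxy)benzofuran-3(2H)-one spiro-linked at C-2 to furan C-3), via sodium alkoxide 13 (not isolated), via 3,5-bis(benzyloxy)benzyne 14 (not isolated)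
Conditions: NaH (1.05 equiv), THF, 0 °C; then 12 (excess), CsF, 18-crown-6, THF, 0 °C → rt
Reagents that add atoms: none
Why: Proposed new method: fluoride removes the silyl group of 12 and triflate leaves to give aryne 14; alkoxide 13 adds to the aryne carbon meta to the neighbouring benzyloxy group, which places the new aryl anion ortho to that inductively stabilizing oxygen, and this anion attacks the methyl ester on the same carbinol carbon and expels methoxide. The closest known reaction type is the aryne annulation of salicylate esters to xanthones (O-arylation followed by intramolecular acyl substitution), transferred here from a phenoxide to the tertiary alkoxide of an α-hydroxy ester and to a five-membered ring. Ring B closes in the 5-exo-trig mode at the ester carbonyl, forming the bond between ketone carbon C-3 and ring A carbon C-3a. No new stereocentre arises: the spiro carbon is the former carbinol carbon, none of whose bonds is broken, so its (R) configuration and the cis relation of its oxygen to the neighbouring aryl group are carried over from 7. The step needs regioselective addition to the aryne, secured by the 3-benzyloxy group (attack at the distal, more distorted aryne carbon), and acylation of the aryl anion in preference to its protonation, secured by the aprotic medium after deprotonation with NaH and by the ester sitting one atom away; every other hydroxyl group is protected.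

Step 8
Reactants: 15 perbenzylated spiro ketone
Product: 16 target CNP0228515.2
Conditions: H2 (1 atm), Pd(OH)2/C, THF/MeOH, rt
Reagents that add atoms: none
Why: Hydrogenolysis of benzylic C–O bonds removes the six benzyl ethers and then the three 4-hydroxybenzyl groups, whereas the two cyclic benzylic ethers (flavan C-2–O-1 and furan C-2–O) are secondary, hindered and expected to cleave far more slowly under these mild conditions; no stereocentre is affected.

Compound list
1 | (−)-epiafzelechin, (2R,3R)-2-(4-hydroxyphenyl)chromane-3,5,7-triol | Oc1cc(O)c2c(c1)O[C@H](c1ccc(O)cc1)[C@H](O)C2 | starting material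
2 | 4-(benzyloxy)benzyl chloride | ClCc1ccc(OCc2ccccc2)cc1 | starting material
3 | (2R,3R)-3,5,7-tris(BOB-oxy)-2-[4-(BOB-oxy)phenyl]chromane (tetra-O-BOB-epiafzelechin) | C(c1ccc(OCc2ccccc2)cc1)Oc1cc(OCc2ccc(OCc3ccccc3)cc2)c2c(c1)O[C@H](c1ccc(OCc3ccc(OCc4ccccc4)cc3)cc1)[C@H](OCc1ccc(OCc3ccccc3)cc1)C2 | intermediate
4 | 8-bromo-tetra-O-BOB-epiafzelechin (2R,3R) | C(c1ccc(OCc2ccccc2)cc1)Oc1cc(OCc2ccc(OCc3ccccc3)cc2)c2c(c1Br)O[C@H](c1ccc(OCc3ccc(OCc4ccccc4)cc3)cc1)[C@H](OCc1ccc(OCc3ccccc3)cc1)C2 | intermediate
5 | 8-lithio-tetra-O-BOB-epiafzelechin (2R,3R), not isolated | C(c1ccc(OCc2ccccc2)cc1)Oc1cc(OCc2ccc(OCc3ccccc3)cc2)c2c(c1[Li])O[C@H](c1ccc(OCc3ccc(OCc4ccccc4)cc3)cc1)[C@H](OCc1ccc(OCc3ccccc3)cc1)C2 | intermediate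
6 | methyl 2-oxo-2-[(2R,3R)-tetra-O-BOB-epiafzelechin-8-yl]acetate | C(c1ccc(OCc2ccccc2)cc1)Oc1cc(OCc2ccc(OCc3ccccc3)cc2)c2c(c1C(=O)C(=O)OC)O[C@H](c1ccc(OCc3ccc(OCc4ccccc4)cc3)cc1)[C@H](OCc1ccc(OCc3ccccc3)cc1)C2 | intermediate
7 | methyl 3-hydroxy-2-[4-(benzyloxy)phenyl]-2,3-dihydrobenzofuran-3-carboxylate fused to the flavan (furan O = flavan O-7, furan C-3 on flavan C-8); furan C-2 (R), C-3 (R), OH cis to aryl; flavan C-2 (R), C-3 (R); BOB ethers on O-3, O-5, O-4' | COC(=O)[C@@]1(O)c2c(cc(OCc4ccc(OCc5ccccc5)cc4)c3c2O[C@H](c2ccc(OCc4ccc(OCc5ccccc5)cc4)cc2)[C@H](OCc2ccc(OCc4ccccc4)cc2)C3)O[C@@H]1c1ccc(OCc2ccccc2)cc1 | intermediate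
8 | 3,5-bis(benzyloxy)phenol | Oc1cc(OCc2ccccc2)cc(OCc2ccccc2)c1 | starting material
9 | 2-bromo-3,5-bis(benzyloxy)phenol | Oc1cc(OCc2ccccc2)cc(OCc2ccccc2)c1Br | intermediate
10 | [2-bromo-3,5-bis(benzyloxy)phenoxy]trimethylsilane, not isolated | C[Si](C)(C)Oc1cc(OCc2ccccc2)cc(OCc2ccccc2)c1Br | intermediate
11 | lithium 3,5-bis(benzyloxy)-2-(trimethylsilyl)phenolate, not isolated | [Li+].[O-]c1cc(OCc2ccccc2)cc(OCc2ccccc2)c1[Si](C)(C)C | intermediate
12 | 3,5-bis(benzyloxy)-2-(trimethylsilyl)phenyl trifluoromethanesulfonate | C[Si](C)(C)c1c(OS(=O)(=O)C(F)(F)F)cc(OCc2ccccc2)cc1OCc1ccccc1 | intermediate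
13 | sodium alkoxide of 7 (same configuration), not isolated | COC(=O)[C@@]1([O-])c2c(cc(OCc4ccc(OCc5ccccc5)cc4)c3c2O[C@H](c2ccc(OCc4ccc(OCc5ccccc5)cc4)cc2)[C@H](OCc2ccc(OCc4ccccc4)cc2)C3)O[C@@H]1c1ccc(OCc2ccccc2)cc1.[Na+] | intermediate
14 | 3,5-bis(benzyloxy)benzyne, not isolated | C1#CC(OCc2ccccc2)=CC(OCc2ccccc2)=C1 | intermediate
15 | perbenzylated target: 4,6-bis(benzyloxy)benzofuran-3(2H)-one spiro-linked at C-2 (R) to the flavan-fused dihydrofuran; furan C-2 (R) bears 4-(benzyloxy)phenyl cis to the benzofuranone ring oxygen; flavan C-2 (R), C-3 (R) with BOB ethers on O-3, O-5, O-4' | O=C1c2c(OCc3ccccc3)cc(OCc3ccccc3)cc2O[C@@]12c1c(cc(OCc4ccc(OCc5ccccc5)cc4)c3c1O[C@H](c1ccc(OCc4ccc(OCc5ccccc5)cc4)cc1)[C@H](OCc1ccc(OCc4ccccc4)cc1)C3)O[C@@H]2c1ccc(OCc3ccccc3)cc1 | intermediate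
16 | CNP0228515.2 (spiro carbon R, furan CH R, flavan 2R,3R) | O=C1c2c(O)cc(O)cc2O[C@@]12c1c(cc(O)c3c1O[C@H](c1ccc(O)cc1)[C@H](O)C3)O[C@@H]2c1ccc(O)cc1 | target

Total steps: 8. Longest linear sequence: 6 (steps 1, 2, 3, 4, 7, 8).

Steps most likely to fail

Step 7 (Proposed new method). The aryl anion may be protonated before it reaches the hindered ester, so that the sequence stops at the open aryl ether. The fallback uses known reactions and runs from 7 back to 15. O-arylation of 7 with the same aryne under protic quench (12, CsF, MeCN, rt; addition of an O–H bond across an aryne) gives the open aryl ether methyl ester F1. Saponification (LiOH, THF/MeOH/H2O, 50 °C) gives the aryloxy acid F2. Intramolecular Friedel–Crafts acylation through the mixed anhydride (trifluoroacetic anhydride, 2,6-di-tert-butyl-4-methylpyridine, CH2Cl2, 0 °C) on the phloroglucinol-type ring, whose two positions ortho to the ether oxygen are equivalent, closes the same bond and gives 15.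

Step 4. The biradical closure has no facial bias from the distant flavan centres, intermolecular photoreduction may compete, and reversible hydrogen abstraction from flavan C-2 could erode that centre. The fallback puts both new centres under reagent control and runs from 4 back to 7. Wittig reaction of 4-(benzyloxy)benzaldehyde with methyl bromo(triphenylphosphoranylidene)acetate (toluene, 80 °C) gives methyl (Z)-2-bromo-3-[4-(benzyloxy)phenyl]prop-2-enoate F3. Bromide 4 is taken through aryllithium 5 (n-BuLi, THF, −78 °C) to the arylzinc chloride F4 (ZnCl2). Negishi coupling of F4 with F3 (Pd(OAc)2, SPhos, THF, 50 °C) gives, with retention of the alkene geometry, the methyl (E)-2,3-diarylacrylate F5 with the two aryl groups cis. Shi epoxidation (fructose-derived ketone of the enantiomeric series that delivers the (2R,3S)-epoxide, KHSO5, K2CO3 buffer, MeCN/H2O, 0 °C) gives the glycidic ester F6. With BF3·OEt2 and pentamethylbenzene (CH2Cl2, −78 °C) the O-7 ether oxygen should open the epoxide at the benzylic carbon in an SN1-like closure that places the aryl group trans to the ester (net inversion at that carbon), and its BOB group is passed to pentamethylbenzene, which gives 7.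

Step 8. Over-reduction may occur: hydrogenolysis of the cyclic benzylic C–O bonds (flavan C-2–O-1, furan C-2–O) or of the quaternary benzylic C–O bond at the spiro carbon. The fallback runs from 15 to 16 without hydrogen: Lewis-acid debenzylation with BCl3 and pentamethylbenzene as cation scavenger (CH2Cl2, −78 °C), which removes benzyl and BOB ethers alike and makes no new isolated compound.

Further compounds
F1 | step 7 | methyl ester of 7 O-arylated at the tertiary oxygen with 3,5-bis(benzyloxy)phenyl (furan 2R,3R; flavan 2R,3R) | COC(=O)[C@@]1(Oc2cc(OCc3ccccc3)cc(OCc3ccccc3)c2)c2c(cc(OCc4ccc(OCc5ccccc5)cc4)c3c2O[C@H](c2ccc(OCc4ccc(OCc5ccccc5)cc4)cc2)[C@H](OCc2ccc(OCc4ccccc4)cc2)C3)O[C@@H]1c1ccc(OCc2ccccc2)cc1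
F2 | step 7 | carboxylic acid corresponding to F1 | OC(=O)[C@@]1(Oc2cc(OCc3ccccc3)cc(OCc3ccccc3)c2)c2c(cc(OCc4ccc(OCc5ccccc5)cc4)c3c2O[C@H](c2ccc(OCc4ccc(OCc5ccccc5)cc4)cc2)[C@H](OCc2ccc(OCc4ccccc4)cc2)C3)O[C@@H]1c1ccc(OCc2ccccc2)cc1
F3 | step 4 | methyl (Z)-2-bromo-3-[4-(benzyloxy)phenyl]prop-2-enoate | COC(=O)/C(Br)=C/c1ccc(OCc2ccccc2)cc1
F4 | step 4 | [(2R,3R)-tetra-O-BOB-epiafzelechin-8-yl]zinc chloride, not isolated | C(c1ccc(OCc2ccccc2)cc1)Oc1cc(OCc2ccc(OCc3ccccc3)cc2)c2c(c1[Zn]Cl)O[C@H](c1ccc(OCc3ccc(OCc4ccccc4)cc3)cc1)[C@H](OCc1ccc(OCc3ccccc3)cc1)C2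
F5 | step 4 | methyl (E)-3-[4-(benzyloxy)phenyl]-2-[(2R,3R)-tetra-O-BOB-epiafzelechin-8-yl]prop-2-enoate | COC(=O)/C(=C/c1ccc(OCc2ccccc2)cc1)c1c(OCc2ccc(OCc3ccccc3)cc2)cc(OCc2ccc(OCc3ccccc3)cc2)c2c1O[C@H](c1ccc(OCc3ccc(OCc4ccccc4)cc3)cc1)[C@H](OCc1ccc(OCc3ccccc3)cc1)C2
F6 | step 4 | methyl (2R,3S)-3-[4-(benzyloxy)phenyl]-2-[(2R,3R)-tetra-O-BOB-epiafzelechin-8-yl]oxirane-2-carboxylate | COC(=O)[C@@]1(O[C@H]1c1ccc(OCc2ccccc2)cc1)c1c(OCc2ccc(OCc3ccccc3)cc2)cc(OCc2ccc(OCc3ccccc3)cc2)c2c1O[C@H](c1ccc(OCc3ccc(OCc4ccccc4)cc3)cc1)[C@H](OCc1ccc(OCc3ccccc3)cc1)C2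
F0 | step 8 | none | none
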